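Isoplagilin is cut at the two-carbon bridge that joins C6 of ring C (the catechol ring whose C1 holds the biaryl bond) to C1 of ring D (the second 3-methoxyphenyl ring). Both bridge carbons are brought in as one acetylene from propiolic acid: 3-iodoanisole arylates its C–H end, then the C6 bromide of ring C arylates its carboxyl end with loss of CO2, so both aryl–alkyne bonds form in one flask. The precursor is a tetra-O-benzyl biaryl bromide that already holds rings A, B and C, made by single Negishi coupling of a symmetrical dibromide. One hydrogenation then saturates the alkyne and frees both catechols.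

Key step: step 6

Assumption: ring A is the first 3-methoxyphenyl ring and ring B the catechol ring joined to it by the first CH2CH2 bridge. Ring C is numbered from its biaryl carbon (C1), which puts its oxygens on C3 and C4 and the second bridge on C6. The alkene of 5 is carried as an E/Z mixture because step 3 removes it.

Step 1
Reactants: 1 3-bromo-4,5-dihydroxybenzaldehyde
Product: 2 3,4-bis(benzyloxy)-5-bromobenzaldehyde
Conditions: BnBr (2.4 equiv), K2CO3, DMF, 60 °C, under N2
Reagents that add atoms: benzyl bromide, BrCc1ccccc1
Why: Williamson ether synthesis, in which the carbonate base deprotonates both acidic phenols for SN2 attack on benzyl bromide while the aldehyde and the aryl bromide stay untouched.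

Step 2
Reactants: 2 3,4-bis(benzyloxy)-5-bromobenzaldehyde; 3 (3-methoxybenzyl)triphenylphosphonium chloride
Product: 5 1,2-bis(benzyloxy)-3-bromo-5-[2-(3-methoxyphenyl)ethenyl]benzene (E/Z mixture), via benzylidenephosphorane 4 (not isolated)
Conditions: KOtBu, THF, 0 °C to rt
Reagents that add atoms: none
Why: Wittig olefination with a semi-stabilised benzylic ylide should give the stilbene as an E/Z mixture, which is acceptable because both isomers converge in step 3 and no stereocentre is involved.

Step 3
Reactants: 5 1,2-bis(benzyloxy)-3-bromo-5-[2-(3-methoxyphenyl)ethenyl]benzene (E/Z mixture)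
Product: 6 1,2-bis(benzyloxy)-3-bromo-5-[2-(3-methoxyphenyl)ethyl]benzene
Conditions: TsNHNH2 (excess, in portions), NaOAc, DME/H2O, reflux
Reagents that add atoms: none
Why: Diimide reduction transfers two hydrogens to the C=C bond in a concerted way and leaves the aryl bromide and the benzyl ethers alone, both of which catalytic hydrogenation would put at risk.

Step 4
Reactants: 7 4,5-dibromobenzene-1,2-diol
Product: 8 1,2-bis(benzyloxy)-4,5-dibromobenzene
Conditions: BnBr (2.4 equiv), K2CO3, DMF, 60 °C, under N2
Reagents that add atoms: benzyl bromide, BrCc1ccccc1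
Why: Williamson ether synthesis on both catechol oxygens, run with exclusion of air because the free catechol is prone to oxidation until it is capped.

Step 5
Reactants: 6 1,2-bis(benzyloxy)-3-bromo-5-[2-(3-methoxyphenyl)ethyl]benzene; 8 1,2-bis(benzyloxy)-4,5-dibromobenzene
Product: 11 1,2-bis(benzyloxy)-3-[4,5-bis(benzyloxy)-2-bromophenyl]-5-[2-(3-methoxyphenyl)ethyl]benzene, via aryllithium 9 (not isolated), via arylzinc chloride 10 (not isolated)
Conditions: 6, n-BuLi, THF, −78 °C; ZnCl2, −78 °C to rt; then 8 (3 equiv), Pd(PPh3)4 (5 mol%), THF, 60 °C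
Reagents that add atoms: none
Why: Bromine–lithium exchange, transmetalation to zinc and Negishi cross-coupling, where the two C–Br bonds of 8 are equivalent, so only single versus double coupling has to be controlled, and this is done by the excess of 8 (recovered afterwards) and by the extra hindrance of the bromide left next to the new biaryl bond.

Step 6
Reactants: 11 1,2-bis(benzyloxy)-3-[4,5-bis(benzyloxy)-2-bromophenyl]-5-[2-(3-methoxyphenyl)ethyl]benzene; 12 propiolic acid; 13 3-iodoanisole
Product: 15 1,2-bis(benzyloxy)-3-{4,5-bis(benzyloxy)-2-[(3-methoxyphenyl)ethynyl]phenyl}-5-[2-(3-methoxyphenyl)ethyl]benzene, via 3-(3-methoxyphenyl)propiolic acid 14 (not isolated)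
Conditions: 12 (1.3 equiv), 13 (1.3 equiv), PdCl2(PPh3)2 (5 mol%), 1,4-bis(diphenylphosphino)butane (10 mol%), DBU (3 equiv), DMSO, rt; then 11 (1.0 equiv), 100 °C
Reagents that add atoms: none
Why: Zerovalent palladium formed from PdCl2(PPh3)2 inserts into the C–I bond of 13 at room temperature and the aryl group is transferred to the terminal carbon of the DBU propiolate (copper-free Sonogashira coupling), giving 14 as its carboxylate with the CO2 unit still in place. On heating, zerovalent palladium inserts into the C6–Br bond of ring C in 11, the carboxylate of 14 replaces bromide on divalent palladium and loses CO2 to give an aryl(alkynyl)palladium species, and reductive elimination forms the alkyne–C6 bond. The closest known reaction type is the one-pot Sonogashira coupling and decarboxylative alkynylation of propiolic acid with an aryl iodide followed by an aryl bromide. No ring is closed and no stereocentre is formed. The step needs chemoselectivity between the two ends of propiolic acid and between the two halides: the iodide reacts cold at the C–H end while the hindered, electron-rich bromide reacts only hot at the carboxyl end, and 11 is added after 13 has been consumed, so that bis(3-methoxyphenyl)acetylene and double arylation by 11 are held back. Any 14 that loses CO2 early becomes 3-ethynylanisole, which can still reach 15 by copper-free Sonogashira coupling with 11.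

Step 7
Reactants: 15 1,2-bis(benzyloxy)-3-{4,5-bis(benzyloxy)-2-[(3-methoxyphenyl)ethynyl]phenyl}-5-[2-(3-methoxyphenyl)ethyl]benzene
Product: 16 isoplagilin, 3-{4,5-dihydroxy-2-[2-(3-methoxyphenyl)ethyl]phenyl}-5-[2-(3-methoxyphenyl)ethyl]benzene-1,2-diol
Conditions: H2 (1 atm), 10% Pd/C, EtOAc/MeOH, rt; filtration and concentration under argon
Reagents that add atoms: none
Why: Heterogeneous catalytic hydrogenation saturates the diarylalkyne to the CH2CH2 bridge and hydrogenolyses the four benzyl aryl ethers to toluene in the same operation, while the aryl methyl ethers and the biaryl bond are inert.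

Compound list
1 | 3-bromo-4,5-dihydroxybenzaldehyde | O=Cc1cc(O)c(O)c(Br)c1 | starting material
2 | 3,4-bis(benzyloxy)-5-bromobenzaldehyde | O=Cc1cc(OCc2ccccc2)c(OCc2ccccc2)c(Br)c1 | intermediate
3 | (3-methoxybenzyl)triphenylphosphonium chloride | COc1cccc(C[P+](c2ccccc2)(c2ccccc2)c2ccccc2)c1.[Cl-] | starting material
4 | (3-methoxybenzylidene)triphenylphosphorane | COc1cccc(C=P(c2ccccc2)(c2ccccc2)c2ccccc2)c1 | intermediate
5 | 1,2-bis(benzyloxy)-3-bromo-5-[2-(3-methoxyphenyl)ethenyl]benzene (E/Z mixture, alkene geometry left open) | COc1cccc(C=Cc2cc(OCc3ccccc3)c(OCc3ccccc3)c(Br)c2)c1 | intermediate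
6 | 1,2-bis(benzyloxy)-3-bromo-5-[2-(3-methoxyphenyl)ethyl]benzene | COc1cccc(CCc2cc(OCc3ccccc3)c(OCc3ccccc3)c(Br)c2)c1 | intermediate
7 | 4,5-dibromobenzene-1,2-diol | Oc1cc(Br)c(Br)cc1O | starting material
8 | 1,2-bis(benzyloxy)-4,5-dibromobenzene | Brc1cc(OCc2ccccc2)c(OCc2ccccc2)cc1Br | intermediate
9 | {2,3-bis(benzyloxy)-5-[2-(3-methoxyphenyl)ethyl]phenyl}lithium | [Li]c1cc(CCc2cccc(OC)c2)cc(OCc2ccccc2)c1OCc1ccccc1 | intermediate
10 | {2,3-bis(benzyloxy)-5-[2-(3-methoxyphenyl)ethyl]phenyl}zinc chloride | Cl[Zn]c1cc(CCc2cccc(OC)c2)cc(OCc2ccccc2)c1OCc1ccccc1 | intermediate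
11 | 1,2-bis(benzyloxy)-3-[4,5-bis(benzyloxy)-2-bromophenyl]-5-[2-(3-methoxyphenyl)ethyl]benzene | COc1cccc(CCc2cc(OCc3ccccc3)c(OCc3ccccc3)c(-c3cc(OCc4ccccc4)c(OCc4ccccc4)cc3Br)c2)c1 | intermediate
12 | propiolic acid | C#CC(=O)O | starting material
13 | 3-iodoanisole | COc1cccc(I)c1 | starting material
14 | 3-(3-methoxyphenyl)propiolic acid (present in the flask as its DBU carboxylate) | COc1cccc(C#CC(=O)O)c1 | intermediate
15 | 1,2-bis(benzyloxy)-3-{4,5-bis(benzyloxy)-2-[(3-methoxyphenyl)ethynyl]phenyl}-5-[2-(3-methoxyphenyl)ethyl]benzene | COc1cccc(CCc2cc(OCc3ccccc3)c(OCc3ccccc3)c(-c3cc(OCc4ccccc4)c(OCc4ccccc4)cc3C#Cc3cccc(OC)c3)c2)c1 | intermediate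
16 | isoplagilin, 3-{4,5-dihydroxy-2-[2-(3-methoxyphenyl)ethyl]phenyl}-5-[2-(3-methoxyphenyl)ethyl]benzene-1,2-diol | COc1cccc(CCc2cc(O)c(O)c(-c3cc(O)c(O)cc3CCc3cccc(OC)c3)c2)c1 | target

Total step count: 7. Longest linear sequence: 6 steps (steps 1, 2, 3, 5, 6 and 7); step 4 is a one-step side branch.

Steps most likely to fail

Step 6. Oxidative addition into the hindered, electron-rich C6–Br bond of ring C may be slow. In that case 14 can lose CO2 and be used up by homocoupling or oligomerisation before the cross-coupling takes place. The fallback sets out from 11 and joins it directly to commercial 3-ethynylanisole (C#Cc1cccc(OC)c1) in a copper-free Sonogashira coupling with PdCl2(MeCN)2, XPhos (2-dicyclohexylphosphino-2',4',6'-triisopropylbiphenyl) and Cs2CO3 in MeCN at 80 °C. The bulky electron-rich phosphine is chosen for hindered aryl bromides, and the absence of copper avoids alkyne dimerisation. The fallback comes back to the route at 15 and makes no new compound (F0).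

Step 5. The product may be arylated a second time at its remaining bromide, or aryllithium 9 may be lost by proton transfer from a benzylic OCH2 group before it reaches zinc. The fallback sets out from 8 and makes the two halogens different. Single bromine–magnesium exchange with i-PrMgCl·LiCl in THF at −15 °C should give [4,5-bis(benzyloxy)-2-bromophenyl]magnesium chloride F1, not isolated. Quenching it with I2 should give 1,2-bis(benzyloxy)-4-bromo-5-iodobenzene F2. Arylzinc chloride 10, made from 6 as in step 5, is then coupled with F2 (1.1 equiv) using Pd(PPh3)4 in THF at rt, where insertion into the C–I bond is much faster than into the C–Br bond. The fallback comes back to the route at 11.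

Step 7. Hydrogenolysis may stall at partly benzylated stages once free catechol groups bind to the palladium surface, and the bis-catechol may oxidise in air during filtration. The fallback sets out from 15 and separates reduction from deprotection. Diimide (TsNHNH2, NaOAc, DME/H2O, reflux) should reduce the alkyne to give tetra-O-benzyl isoplagilin F3. The four benzyl ethers are then cleaved with BCl3 and pentamethylbenzene as cation scavenger in CH2Cl2 at −78 °C, followed by a MeOH quench. The aryl methyl ethers should survive these conditions. The fallback comes back to the route at 16.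

Further compounds
F0 | step 6 | none | none
F1 | step 5 | [4,5-bis(benzyloxy)-2-bromophenyl]magnesium chloride (not isolated) | Cl[Mg]c1cc(OCc2ccccc2)c(OCc2ccccc2)cc1Br
F2 | step 5 | 1,2-bis(benzyloxy)-4-bromo-5-iodobenzene | Brc1cc(OCc2ccccc2)c(OCc2ccccc2)cc1I
F3 | step 7 | tetra-O-benzyl isoplagilin, 1,2-bis(benzyloxy)-3-{4,5-bis(benzyloxy)-2-[2-(3-methoxyphenyl)ethyl]phenyl}-5-[2-(3-methoxyphenyl)ethyl]benzene | COc1cccc(CCc2cc(OCc3ccccc3)c(OCc3ccccc3)c(-c3cc(OCc4ccccc4)c(OCc4ccccc4)cc3CCc3cccc(OC)c3)c2)c1
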